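**Strategy.** Everything rests on cutting the lactone O6–C12(=O)–C11(=C13)–C7 at O6–C12 and C12–C11. This exposes a cis-2-ethynylcyclohexanol on the cyclohexane ring C5–C10: the C6 hydroxyl and the C7 ethynyl group on neighbouring ring carbons, on the same face, are the feature the key step exploits. A palladium-catalysed cyclocarbonylation inserts CO as C12 and closes the cis-fused α-methylene-γ-lactone ring in one operation, without touching a stereocentre. Its precursor already carries all six stereocentres: free C6–OH, the C7 and C8 hydroxyls tied as an acetonide, free C9–OH and a terminal alkyne on C7. The ring comes from (1R,5R)-verbenone; an epoxide and a 1,2-diketone deliver the four oxygens.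

Key step: step 12

Remark: the monocyclic compounds keep the atom numbers C5–C13 of the target; β is the ring face of the C10 methyl group and α the face of the C10 vinyl group, so the target is 5β-isopropenyl, 6β-O (lactone), 7α-OH (C11 on the β face), 8α-OH and 9β-O-angeloyl; the key-step precursor is therefore a 6β,7α-trans-diol derivative in which the C6 hydroxyl is cis to the ethynyl group.

Step 1
Reactants: 1 (1R,5R)-(+)-verbenone; 2 vinylmagnesium bromide
Product: 4 4,6,6-trimethyl-4-vinylbicyclo[3.1.1]heptan-2-one with the vinyl group on the face opposite the CMe2 bridge, via bromomagnesium enolate 3 (not isolated)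
Conditions: CuI (cat.), THF, −40 to 0 °C; then aq. NH4Cl
Reagents that add atoms: vinylmagnesium bromide, C=C[Mg]Br
Why: Copper-catalysed conjugate addition of the Grignard reagent to the β,β-disubstituted enone should deliver the vinyl group to C4 from the face opposite the gem-dimethyl bridge, which sets the future C10 quaternary centre (vinyl α, methyl β).

Step 2
Reactants: 4 4-vinylverbanone
Product: 5 C7=C8 enol acetate (C8–OAc) of 5β-isopropenyl-10β-methyl-10α-vinylcyclohexan-8-one
Conditions: Zn(OAc)2, BF3·OEt2, Ac2O, 0 °C to rt
Reagents that add atoms: acetic anhydride, CC(=O)OC(C)=O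
Why: Lewis-acid activation of the ketone should trigger a Grob-type heterolysis of the strained cyclobutane bond between the carbonyl α-carbon and the CMe2 carbon, the tertiary cation losing a proton to give the isopropenyl group and the enolate being O-acetylated, so that C5 and C10 keep their configuration (isopropenyl cis to the C10 methyl) and the enol double bond sits at C7=C8.

Step 3
Reactants: 5 enol acetate
Product: 6 (4S,5S)-4-isopropenyl-5-methyl-5-vinylcyclohex-2-en-1-one (C6=C7 enone, C8=O)
Conditions: Pd(OAc)2 (cat.), dppe (cat.), Bu3SnOMe (cat.), allyl methyl carbonate, MeCN, reflux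
Reagents that add atoms: none
Why: Palladium-catalysed dehydrogenation of the enol acetate (Saegusa–Ito-type β-hydride elimination from the palladium enolate formed through the tin enolate) should give the C6=C7 enone, the regiochemistry being fixed by the enol acetate and by the lack of hydrogen on C10.

Step 4
Reactants: 6 enone
Product: 7 C7-iodo enone (2-iodo derivative of 6)
Conditions: I2, pyridine/CH2Cl2, 0 °C to rt
Reagents that add atoms: iodine, II
Why: α-Iodination of the cyclic enone by conjugate addition of pyridine, iodination of the enolate and elimination (Morita–Baylis–Hillman-type mechanism) is specific for the electron-poor C6=C7 bond and should leave the vinyl and isopropenyl groups alone.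

Step 5
Reactants: 7 C7-iodo enone; 8 ethynyltrimethylsilane
Product: 9 C7-(trimethylsilylethynyl) enone
Conditions: PdCl2(PPh3)2 (cat.), CuI (cat.), iPr2NH, THF, rt
Reagents that add atoms: ethynyltrimethylsilane, C#C[Si](C)(C)C
Why: Sonogashira coupling of an α-iodoenone with a terminal alkyne is a standard sp2–sp coupling that runs at room temperature and tolerates the enone and the isolated alkenes.

Step 6
Reactants: 9 alkynyl enone
Product: 10 6α,7α-epoxy-7β-(trimethylsilylethynyl) 8-ketone (oxirane oxygen on the α face, anti to the 5β-isopropenyl group)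
Conditions: t-BuOOH (decane), DBU, CH2Cl2, 0 °C to rt
Reagents that add atoms: tert-butyl hydroperoxide, CC(C)(C)OO
Why: Weitz–Scheffer nucleophilic epoxidation attacks only the enone double bond, and the peroxide anion should add to C6 anti to the neighbouring 5β-isopropenyl group and to the pseudoaxial C10 methyl, so that both new C–O bonds (C6 and C7) lie on the α face.

Step 7
Reactants: 10 epoxy ketone
Product: 12 9-hydroxy-6α,7α-epoxy 8-ketone (9α-OH epimer expected to predominate; both epimers are carried on), via potassium enolate 11 (not isolated)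
Conditions: KN(SiMe3)2, THF, −78 °C; then 2-(phenylsulfonyl)-3-phenyloxaziridine, −78 °C; aq. NH4Cl
Reagents that add atoms: 2-(phenylsulfonyl)-3-phenyloxaziridine, O=S(=O)(c1ccccc1)N1OC1c1ccccc1
Why: Because C7 is quaternary the ketone can enolise only toward C9, and Davis oxidation of the potassium enolate should give the acyloin, whose C9 configuration is of no consequence since the carbinol is oxidised in step 8.

Step 8
Reactants: 12 acyloin
Product: 13 6α,7α-epoxy-7β-(trimethylsilylethynyl) 8,9-dione
Conditions: Dess–Martin periodinane, CH2Cl2, 0 °C to rt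
Reagents that add atoms: none
Why: Dess–Martin oxidation of the acyloin should give the 1,2-diketone, which cannot enolise because C7 and C10 are quaternary, under neutral conditions that spare the oxirane and the silylalkyne.

Step 9
Reactants: 13 epoxy dione
Product: 14 6β,7α-dihydroxy-7β-(trimethylsilylethynyl) 8,9-dione (trans-diaxial diol, C6–OH cis to the alkynyl group)
Conditions: HClO4 (aq., cat.), THF/H2O, rt
Reagents that add atoms: water, O
Why: In the acid-catalysed hydrolysis of the oxirane C7 is quaternary and flanked by a carbonyl group, so water should attack C6 with inversion in the trans-diaxial sense (Fürst–Plattner rule), which sets C6β–OH, keeps C7α–OH and thereby places the C6 hydroxyl cis to the alkynyl group.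

Step 10
Reactants: 14 diol dione
Product: 15 6β,7α,8α,9β-tetraol bearing the 7β-(trimethylsilylethynyl) group
Conditions: Me4NBH(OAc)3, MeCN/AcOH (1:1), −30 to 0 °C
Reagents that add atoms: none
Why: In this Evans–Saksena reduction the axial C6β hydroxyl should deliver hydride to the β face of C8 and the axial C7α hydroxyl, together with the new C8α hydroxyl, to the α face of C9, each by anti-selective intramolecular transfer, which sets C8α–OH and C9β–OH (both equatorial).

Step 11
Reactants: 15 tetraol
Product: 17 7β-ethynyl-7α,8α-O-isopropylidene-6β,9β-diol (cyclocarbonylation precursor), via silylated acetonide 16 (not isolated)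
Conditions: Me2C(OMe)2, PPTS (cat.), acetone, rt; then K2CO3, MeOH, rt
Reagents that add atoms: 2,2-dimethoxypropane, COC(C)(C)OC
Why: Acid-catalysed ketalisation under equilibrium control should pick the only cis-vicinal diol (C7α/C8α; C6/C7 and C8/C9 are trans), and carbonate-catalysed methanolysis then cleaves the C(sp)–Si bond without affecting the ketal.

Step 12
Reactants: 17 ethynyl acetonide diol; 18 carbon monoxide
Product: 19 cis-fused α-methylene-γ-lactone O6–C12(=O)–C11(=C13H2)–C7 (6β,12-olide) with 7α,8α-O-isopropylidene and free 9β-OH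
Conditions: PdCl2 (cat.), SnCl2 (cat.), PPh3 (cat.), CO (8 atm), MeCN, 75 °C
Reagents that add atoms: carbon monoxide, [C-]#[O+]
Why: Divalent palladium (PdCl2/SnCl2/PPh3) should convert the C6β hydroxyl and CO into an alkoxycarbonylpalladium species, which adds syn across the ethynyl group on C7 and is released by protonolysis of the vinylpalladium, giving the exocyclic C11=C13 methylene and returning the catalyst. The closest known reaction is the palladium-catalysed cyclocarbonylation of cis-2-ethynylcyclohexanol to the cis-fused α-methylene-γ-butyrolactone with the same catalyst system. The ring O6–C12–C11–C7–C6 closes in the 5-exo-dig mode and forms the bonds O6–C12 and C12–C11. No stereocentre is created: the cis ring fusion follows from the C6β hydroxyl and the C7β ethynyl group set in steps 6 and 9. Chemoselectivity is secured by the substrate, since the C7 and C8 oxygens are locked in the acetonide, the C9 hydroxyl could reach the alkyne only through a bridged six-membered ring, and the vinyl and isopropenyl groups have no hydroxyl placed for ring closure and insert far more slowly than the alkyne under these non-oxidative conditions.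

Step 13
Reactants: 19 lactone acetonide; 20 angelic acid
Product: 22 9β-O-angeloyl lactone acetonide, via mixed anhydride 21 (not isolated)
Conditions: 20, 2,4,6-trichlorobenzoyl chloride, Et3N, toluene, rt; then 19, 80 °C
Reagents that add atoms: angelic acid, OC(=O)/C(C)=C\C
Why: Yamaguchi esterification through the preformed mixed anhydride, run without a nucleophilic catalyst, should acylate the only free hydroxyl (C9) and keep the Z geometry of the angelate.

Step 14
Reactants: 22 angelate acetonide
Product: 23 target CNP0114166.3
Conditions: AcOH/H2O (4:1), 45 °C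
Reagents that add atoms: none
Why: Mild acid-catalysed hydrolysis of the isopropylidene ketal should free the C7 and C8 hydroxyls without touching a stereocentre, the angelate, the α-methylene lactone or the alkenes.

**Compound list**

1 | (1R,5R)-(+)-verbenone, (1R,5R)-4,6,6-trimethylbicyclo[3.1.1]hept-3-en-2-one | CC1=CC(=O)[C@@H]2C[C@H]1C2(C)C | starting material
2 | vinylmagnesium bromide | C=C[Mg]Br | starting material
3 | bromomagnesium C2 enolate of 4 (vinyl anti to the CMe2 bridge) | C=C[C@]1(C)C=C(O[Mg]Br)[C@@H]2C[C@H]1C2(C)C | intermediate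
4 | 4,6,6-trimethyl-4-vinylbicyclo[3.1.1]heptan-2-one, vinyl on the face opposite the CMe2 bridge, bridgeheads as in 1 | C=C[C@]1(C)CC(=O)[C@@H]2C[C@H]1C2(C)C | intermediate
5 | C7=C8 enol acetate: 1-acetoxy-4-isopropenyl-5-methyl-5-vinylcyclohex-1-ene, isopropenyl cis to the methyl group | C=C[C@@]1(C)[C@H](C(=C)C)CC=C(OC(C)=O)C1 | intermediate
6 | (4S,5S)-4-isopropenyl-5-methyl-5-vinylcyclohex-2-en-1-one (C6=C7, C8=O) | C=C[C@@]1(C)[C@H](C(=C)C)C=CC(=O)C1 | intermediate
7 | 2-iodo derivative of 6 (iodine on C7) | C=C[C@@]1(C)[C@H](C(=C)C)C=C(I)C(=O)C1 | intermediate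
8 | ethynyltrimethylsilane | C#C[Si](C)(C)C | starting material
9 | 2-(trimethylsilylethynyl) derivative of 6 (alkyne on C7) | C=C[C@@]1(C)[C@H](C(=C)C)C=C(C#C[Si](C)(C)C)C(=O)C1 | intermediate
10 | 6α,7α-epoxy-7β-(trimethylsilylethynyl) 8-ketone, 5β-isopropenyl, 10β-methyl, 10α-vinyl | C=C[C@@]1(C)[C@H](C(=C)C)[C@H]2O[C@@]2(C#C[Si](C)(C)C)C(=O)C1 | intermediate
11 | potassium C8=C9 enolate of 10 | C=C[C@@]1(C)[C@H](C(=C)C)[C@H]2O[C@@]2(C#C[Si](C)(C)C)C([O-])=C1.[K+] | intermediate
12 | 9-hydroxy derivative of 10 (9α-OH epimer drawn) | C=C[C@@]1(C)[C@H](C(=C)C)[C@H]2O[C@@]2(C#C[Si](C)(C)C)C(=O)[C@H]1O | intermediate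
13 | 6α,7α-epoxy-7β-(trimethylsilylethynyl) 8,9-dione | C=C[C@@]1(C)[C@H](C(=C)C)[C@H]2O[C@@]2(C#C[Si](C)(C)C)C(=O)C1=O | intermediate
14 | 6β,7α-dihydroxy-7β-(trimethylsilylethynyl) 8,9-dione | C=C[C@@]1(C)[C@H](C(=C)C)[C@H](O)[C@](O)(C#C[Si](C)(C)C)C(=O)C1=O | intermediate
15 | 6β,7α,8α,9β-tetrahydroxy-7β-(trimethylsilylethynyl) cyclohexane, 5β-isopropenyl, 10β-methyl, 10α-vinyl | C=C[C@@]1(C)[C@H](C(=C)C)[C@H](O)[C@](O)(C#C[Si](C)(C)C)[C@@H](O)[C@@H]1O | intermediate
16 | 7α,8α-O-isopropylidene derivative of 15 | C=C[C@@]1(C)[C@H](C(=C)C)[C@H](O)[C@@]2(C#C[Si](C)(C)C)OC(C)(C)O[C@H]2[C@@H]1O | intermediate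
17 | 7β-ethynyl-7α,8α-O-isopropylidene-6β,9β-diol (key-step precursor) | C=C[C@@]1(C)[C@H](C(=C)C)[C@H](O)[C@@]2(C#C)OC(C)(C)O[C@H]2[C@@H]1O | intermediate
18 | carbon monoxide | [C-]#[O+] | starting material
19 | cis-fused α-methylene-γ-lactone (6β,12-olide), 7α,8α-O-isopropylidene, 9β-OH (key-step product) | C=C[C@@]1(C)[C@H](C(=C)C)[C@@H]2OC(=O)C(=C)[C@@]23OC(C)(C)O[C@H]3[C@@H]1O | intermediate
20 | angelic acid, (Z)-2-methylbut-2-enoic acid | OC(=O)/C(C)=C\C | starting material
21 | angelic 2,4,6-trichlorobenzoic anhydride | O=C(OC(=O)/C(C)=C\C)c1c(Cl)cc(Cl)cc1Cl | intermediate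
22 | 9β-O-angeloyl derivative of 19 | C=C[C@@]1(C)[C@H](C(=C)C)[C@@H]2OC(=O)C(=C)[C@@]23OC(C)(C)O[C@H]3[C@@H]1OC(=O)/C(C)=C\C | intermediate
23 | CNP0114166.3: 9β-angeloyloxy-7α,8α-dihydroxy-5β-isopropenyl-10β-methyl-10α-vinyl 6β,12-olide with C11=C13 methylene | C=C[C@@]1(C)[C@H](C(=C)C)[C@@H]2OC(=O)C(=C)[C@]2(O)[C@@H](O)[C@@H]1OC(=O)/C(C)=C\C | target

**Step count.** Total: 14 steps. Longest linear sequence: 14 steps (1 to 23).

**Steps most likely to fail**

Step 12 (key step). The hindered axial C6 hydroxyl may be slow to form the alkoxycarbonylpalladium species, the Lewis-acidic tin salt may open the ketal, or the alkyne may be consumed by oligomerisation before ring closure. The fallback sets out from 17 and turns the alkyne into a vinyl halide that is carbonylated by oxidative addition. Molybdenum-catalysed hydrostannation [Bu3SnH, Mo(CO)3(CNtBu)3 (cat.), THF, 55 °C] should place tin on the internal alkyne carbon next to the propargylic oxygen and give the 7β-[1-(tributylstannyl)vinyl] acetonide diol F1. Tin–iodine exchange (I2, CH2Cl2, 0 °C) then gives the 7β-(1-iodovinyl) acetonide diol F2. Carbonylative lactonisation with zerovalent palladium [Pd(PPh3)4 (cat.), CO (1 atm), Et3N, MeCN, 60 °C] closes the same lactone and comes back to the route at 19.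

Step 10. Facial control may be lost through undirected hydride transfer to the activated diketone or through delivery from the tertiary C7 hydroxyl to the α face of C8.

Step 9. The oxirane, deactivated by two carbonyl groups, may open sluggishly at the hindered C6 (attack syn to the axial C10 methyl), or acid may induce acyl migration with ring contraction of the diketone. The fallback sets out from 12 and opens the oxirane one oxidation level earlier. Hydrolysis of the acyloin (HClO4, THF/H2O, rt) gives the 6β,7α,9-trihydroxy 8-ketone F3. Cu(OAc)2 (aq. AcOH, 50 °C), a divalent copper oxidant specific for acyloins, then oxidises only the C9 carbinol next to the ketone, leaves the C6 hydroxyl and comes back to the route at 14.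

**Further compounds**

F1 | step 12 | 7β-[1-(tributylstannyl)vinyl]-7α,8α-O-isopropylidene-6β,9β-diol | C=C[C@@]1(C)[C@H](C(=C)C)[C@H](O)[C@@]2(C(=C)[Sn](CCCC)(CCCC)CCCC)OC(C)(C)O[C@H]2[C@@H]1O
F2 | step 12 | 7β-(1-iodovinyl)-7α,8α-O-isopropylidene-6β,9β-diol | C=C[C@@]1(C)[C@H](C(=C)C)[C@H](O)[C@@]2(C(I)=C)OC(C)(C)O[C@H]2[C@@H]1O
F3 | step 9 | 6β,7α,9α-trihydroxy-7β-(trimethylsilylethynyl) 8-ketone | C=C[C@@]1(C)[C@H](C(=C)C)[C@H](O)[C@](O)(C#C[Si](C)(C)C)C(=O)[C@H]1O
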